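**Plan**

- Feature: the furofuran (3,7-dioxabicyclo[3.3.0]octane, primed numbers; C2' on C5 of dihydrobenzofuran ring B, C6' on the syringyl ring) differs from an all-trans 1,2-diaryl-3,4-bis(hydroxymethyl)cyclobutane only in having the benzylic C–O bonds C2'–O3' and C6'–O7' in place of a C2'–C6' bond; the C1'–C5' bond is common to both.
- Retrosynthesis: (a) phenolic benzyl ether off; (b) cut C2'–O3' and C6'–O7' and join C2'–C6' (cyclobutane 15); (c) cut C2'–C6' and C1'–C5' ([2+2]) to two cinnamates held on trans-cyclohexane-1,2-diol; (d) cut the aryl–vinyl bond (Heck), then the C2–C3 bond of the dihydrobenzofuran (carbene C–H insertion) and the aryl–C bond to the diazo ester.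
- Forward ring order: dihydrofuran ring (step 4), then the cyclobutane with a temporary eight-membered bis-lactone (step 10), then both tetrahydrofuran rings at once while the cyclobutane opens (step 12).
- Stereochemistry: the target SMILES encodes a 2,3-cis (2S,3S) dihydrobenzofuran, set by a chiral dirhodium carboxylate; C1'/C5' (R,R) come from the diol tether in the photocycloaddition; C2'/C6' (S,S) arise in the key step under control of the adjacent bridgeheads.

Key step: step 12

Assumption: the facial sense of Rh2(R-PTTL)4 (taken by analogy as giving the 2S ring) is as stated; if it proves opposite, the enantiomeric catalyst is used and nothing else changes. The enantiomer of the diol tether that leads to cyclobutane 15 is chosen by trial.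

**Route**

Step 1
Reactants: 1 4-bromo-2-methoxyphenol
Product: 2 4-bromo-2-iodo-6-methoxyphenol
Conditions: I2, NaHCO3, THF/H2O, rt
Reagents that add atoms: iodine, II
Why: Electrophilic aromatic iodination of the phenoxide goes ortho to oxygen because the para position is blocked by bromine, as in the iodination of vanillin.

Step 2
Reactants: 2 4-bromo-2-iodo-6-methoxyphenol; 3 [4-(benzyloxy)-3-methoxyphenyl]methanol
Product: 4 2-{[4-(benzyloxy)-3-methoxyphenyl]methoxy}-5-bromo-1-iodo-3-methoxybenzene
Conditions: PPh3, DIAD, THF, 0 °C to rt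
Reagents that add atoms: none
Why: Mitsunobu etherification, in which the acidic di-ortho-substituted phenol displaces the alkoxyphosphonium ion of the primary benzylic alcohol, so that no labile p-alkoxybenzyl halide has to be made.

Step 3
Reactants: 4 aryl iodide
Product: 5 ethyl 2-(2-{[4-(benzyloxy)-3-methoxyphenyl]methoxy}-5-bromo-3-methoxyphenyl)-2-diazoacetate
Conditions: N2CHCO2Et, Pd(PPh3)4 (5 mol%), Ag2CO3 (0.5 equiv), Et3N, toluene, rt
Reagents that add atoms: ethyl diazoacetate, CCOC(=O)C=[N+]=[N-]
Why: Palladium-catalysed cross-coupling of an aryl iodide with an acceptor diazo compound (C–H arylation of the diazoacetate with retention of the diazo group), the oxidative addition to zerovalent palladium taking place at C–I and not at C–Br at room temperature.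

Step 4
Reactants: 5 aryl diazoacetate
Product: 6 ethyl (2S,3R)-2-[4-(benzyloxy)-3-methoxyphenyl]-5-bromo-7-methoxy-2,3-dihydro-1-benzofuran-3-carboxylate (2,3-cis)
Conditions: Rh2(R-PTTL)4 (dirhodium tetrakis[N-phthaloyl-(R)-tert-leucinate], 1 mol%), toluene, −60 °C
Reagents that add atoms: none
Why: Intramolecular 1,5 C–H insertion of the donor/acceptor rhodium carbene into the benzylic ether C–H bond, a concerted process that is known to give the 2,3-cis ring on closely related 5-bromo substrates, with the chiral carboxylate ligands setting C2 and C3 together as (2S,3R).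

Step 5
Reactants: 6 cis ester
Product: 7 {(2S,3S)-2-[4-(benzyloxy)-3-methoxyphenyl]-5-bromo-7-methoxy-2,3-dihydro-1-benzofuran-3-yl}methanol (2,3-cis)
Conditions: i-Bu2AlH (3 equiv), CH2Cl2, −78 to −20 °C; aq. KNaC4H4O6
Reagents that add atoms: none
Why: Ester reduction with a non-basic aluminium hydride at low temperature is faster than enolisation, so the epimerisable cis C3 centre is kept (3R becomes 3S by a change of priorities only) and the aryl bromide is untouched.

Step 6
Reactants: 8 sinapic acid
Product: 9 (E)-3-(4-acetoxy-3,5-dimethoxyphenyl)prop-2-enoic acid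
Conditions: Ac2O, pyridine, rt; then H2O
Reagents that add atoms: acetic anhydride, CC(=O)OC(C)=O
Why: Acyl transfer to the phenol masks the syringol through esterification, Heck coupling and irradiation, and the acetate falls without an extra step in the LiAlH4 reduction of step 11.

Step 7
Reactants: 9 O-acetylsinapic acid; 10 trans-cyclohexane-1,2-diol (3 equiv, the enantiomer that gives the (1R,2R,3S,4S)-cyclobutane in step 10)
Product: 11 trans-2-hydroxycyclohexyl (E)-3-(4-acetoxy-3,5-dimethoxyphenyl)prop-2-enoate
Conditions: EDC·HCl, DMAP (cat.), CH2Cl2, 0 °C to rt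
Reagents that add atoms: none
Why: Carbodiimide (Steglich) esterification, in which the two hydroxyl groups of the C2-symmetric diol are homotopic so that monoacylation gives one compound and the excess of diol suppresses the diester.

Step 8
Reactants: 11 monoester
Product: 12 trans-2-(acryloyloxy)cyclohexyl (E)-3-(4-acetoxy-3,5-dimethoxyphenyl)prop-2-enoate
Conditions: CH2=CHCOCl, Et3N, CH2Cl2, 0 °C
Reagents that add atoms: acryloyl chloride, C=CC(Cl)=O
Why: Acylation of the remaining secondary alcohol with an acid chloride installs the acrylate that will carry the second aryl group.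

Step 9
Reactants: 7 bromo alcohol; 12 acrylate
Product: 13 trans-cyclohexane-1,2-diyl mixed diester of (E)-4-acetoxy-3,5-dimethoxycinnamic acid and (E)-3-{(2S,3S)-2-[4-(benzyloxy)-3-methoxyphenyl]-3-(hydroxymethyl)-7-methoxy-2,3-dihydro-1-benzofuran-5-yl}prop-2-enoic acid
Conditions: Pd2(dba)3 (2.5 mol%), [HP(t-Bu)3]BF4 (10 mol%), Cy2NMe, dioxane, 50 °C
Reagents that add atoms: none
Why: Heck reaction, in which the arylpalladium species inserts into the monosubstituted acrylate far faster than into the 1,2-disubstituted sinapate and syn β-hydride elimination gives the E-alkene, at a temperature mild enough for the aryl acetate.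

Step 10
Reactants: 13 tethered dicinnamate
Product: 14 (1R,2R,3S,4S)-cyclobutane-1,2-dicarboxylate bis-lactone of trans-cyclohexane-1,2-diol (all-trans; trans-fused eight-membered ring), carrying the acetylated syringyl ring on C3 and the dihydrobenzofuran-5-yl group on C4
Conditions: hν (350 nm, Pyrex), degassed MeCN (3 mM), rt
Reagents that add atoms: none
Why: Intramolecular head-to-head [2+2] photocycloaddition of a diol-tethered dicinnamate (truxinate formation), in which the diequatorial trans-diol fixes the O–C–C–O torsion so that the two s-cis cinnamoyl arms cross in one sense and, with the chosen diol enantiomer, join their α-Si faces, setting C1 and C2 as R,R and trans, while suprafacial addition to the E-alkenes places each aryl trans to its ester (C3 and C4 S,S), a pair of centres that is erased again in step 12.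

Step 11
Reactants: 14 bis-lactone
Product: 15 [(1R,2R,3S,4S)-3-(4-hydroxy-3,5-dimethoxyphenyl)-4-{(2S,3S)-2-[4-(benzyloxy)-3-methoxyphenyl]-3-(hydroxymethyl)-7-methoxy-2,3-dihydro-1-benzofuran-5-yl}cyclobutane-1,2-diyl]dimethanol (all-trans)
Conditions: LiAlH4, THF, 0 °C to rt; aq. KNaC4H4O6
Reagents that add atoms: none
Why: Hydride reduction of both lactone carbonyls and of the aryl acetate detaches the tether and frees the two hydroxymethyl groups and the syringol in one operation without touching a stereocentre.

Step 12
Reactants: 15 cyclobutane triol phenol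
Product: 17 O-benzyl ether of the target (furofuran 1'R,2'S,5'R,6'S; benzyl on the guaiacyl oxygen), via quinone methide 16 (not isolated)
Conditions: PhI(OAc)2 (1.05 equiv), (CF3)2CHOH/CH2Cl2 (4:1), −20 to 0 °C; then aq. NaHCO3/Na2S2O3
Reagents that add atoms: none
Why: Ligand exchange of the syringol on PhI(OAc)2 and two-electron oxidation in the ionising, non-nucleophilic (CF3)2CHOH give a phenoxenium ion whose para substituent is the strained cyclobutane, and the C3–C4 bond, the only one flanked by both aryl groups, breaks heterolytically with relief of ring strain to a p-quinone methide at C3 (future C6') and a benzylic cation at C4 (future C2') that is stabilised by the para ring oxygen O1 of the dihydrobenzofuran. The closest known reaction type is the oxidative ring opening of 1,2-diarylcyclobutanes to bis-quinone-methide equivalents with capture by oxygen nucleophiles, the same bis-electrophile that closes to furofurans in 8–8' phenol coupling. Both tetrahydrofuran rings close 5-exo-trig: the hydroxymethyl group on C2 adds to the cation (C2'–O3', giving 16), then the hydroxymethyl group on C1 adds to the quinone methide with rearomatisation (C6'–O7'), the only other intramolecular options for oxygen being four-membered rings. The new centres C2' and C6' are each set by the neighbouring bridgehead, the aryl group taking the exo position trans to the vicinal ring carbon in the envelope transition state (2'S,6'S), while the untouched trans C1/C2 pair becomes the cis ring fusion (1'R,5'R). The step needs oxidation of one arene only and oxygen capture in preference to Friedel–Crafts closure, and these are secured by the single free phenol (the guaiacol is benzylated), the low temperature and short reaction time, and the proximity of the two reacting alcohols, the third primary alcohol on the dihydrobenzofuran being unable to reach either electrophilic carbon.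

Step 13
Reactants: 17 O-benzyl ether
Product: 18 CNP0126146.1 (target)
Conditions: H2 (1 atm), 10% Pd/C, EtOAc, rt, stopped at consumption of 17
Reagents that add atoms: none
Why: Hydrogenolysis of an aryl benzyl ether is much faster than that of the cyclic benzylic ethers of the furofuran and dihydrobenzofuran, so neutral conditions and a short reaction time should free the guaiacol alone.

**Compound list**

1 | 4-bromo-2-methoxyphenol | COc1cc(Br)ccc1O | starting material
2 | 4-bromo-2-iodo-6-methoxyphenol | COc1cc(Br)cc(I)c1O | intermediate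
3 | [4-(benzyloxy)-3-methoxyphenyl]methanol | COc1cc(CO)ccc1OCc1ccccc1 | starting material
4 | 2-{[4-(benzyloxy)-3-methoxyphenyl]methoxy}-5-bromo-1-iodo-3-methoxybenzene | COc1cc(Br)cc(I)c1OCc1ccc(OCc2ccccc2)c(OC)c1 | intermediate
5 | ethyl 2-(2-{[4-(benzyloxy)-3-methoxyphenyl]methoxy}-5-bromo-3-methoxyphenyl)-2-diazoacetate | CCOC(=O)C(=[N+]=[N-])c1cc(Br)cc(OC)c1OCc1ccc(OCc2ccccc2)c(OC)c1 | intermediate
6 | ethyl (2S,3R)-2-[4-(benzyloxy)-3-methoxyphenyl]-5-bromo-7-methoxy-2,3-dihydro-1-benzofuran-3-carboxylate (cis) | COc1cc([C@H]2Oc3c(OC)cc(Br)cc3[C@H]2C(=O)OCC)ccc1OCc1ccccc1 | intermediate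
7 | {(2S,3S)-2-[4-(benzyloxy)-3-methoxyphenyl]-5-bromo-7-methoxy-2,3-dihydro-1-benzofuran-3-yl}methanol (cis) | COc1cc([C@H]2Oc3c(OC)cc(Br)cc3[C@H]2CO)ccc1OCc1ccccc1 | intermediate
8 | sinapic acid | COc1cc(/C=C/C(=O)O)cc(OC)c1O | starting material
9 | (E)-3-(4-acetoxy-3,5-dimethoxyphenyl)prop-2-enoic acid | COc1cc(/C=C/C(=O)O)cc(OC)c1OC(C)=O | intermediate
10 | trans-cyclohexane-1,2-diol (one enantiomer; diol stereocentres left unspecified in the SMILES of 10–14) | OC1CCCCC1O | starting material
11 | trans-2-hydroxycyclohexyl (E)-3-(4-acetoxy-3,5-dimethoxyphenyl)prop-2-enoate | COc1cc(/C=C/C(=O)OC2CCCCC2O)cc(OC)c1OC(C)=O | intermediate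
12 | trans-2-(acryloyloxy)cyclohexyl (E)-3-(4-acetoxy-3,5-dimethoxyphenyl)prop-2-enoate | COc1cc(/C=C/C(=O)OC2CCCCC2OC(=O)C=C)cc(OC)c1OC(C)=O | intermediate
13 | trans-cyclohexane-1,2-diyl mixed (E,E)-dicinnamate (acetylsinapate and dihydrobenzofuran-5-acrylate) | COc1cc([C@H]2Oc3c(OC)cc(/C=C/C(=O)OC4CCCCC4OC(=O)/C=C/c4cc(OC)c(OC(C)=O)c(OC)c4)cc3[C@H]2CO)ccc1OCc1ccccc1 | intermediate
14 | all-trans (1R,2R,3S,4S)-cyclobutane bis-lactone on the trans-cyclohexanediol tether | COc1cc([C@H]2Oc3c(OC)cc([C@@H]4[C@H]5C(=O)OC6CCCCC6OC(=O)[C@@H]5[C@H]4c4cc(OC)c(OC(C)=O)c(OC)c4)cc3[C@H]2CO)ccc1OCc1ccccc1 | intermediate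
15 | all-trans (1R,2R,3S,4S)-3-syringyl-4-(dihydrobenzofuran-5-yl)cyclobutane-1,2-dimethanol (free syringol, benzylated guaiacol) | COc1cc([C@H]2Oc3c(OC)cc([C@@H]4[C@@H](CO)[C@H](CO)[C@H]4c4cc(OC)c(O)c(OC)c4)cc3[C@H]2CO)ccc1OCc1ccccc1 | intermediate
16 | 2,6-dimethoxy-p-quinone methide bearing the 2-aryl-4-(hydroxymethyl)tetrahydrofuran-3-yl group on the methide carbon (first tetrahydrofuran ring closed) | COc1cc([C@H]2Oc3c(OC)cc([C@H]4OC[C@H](C=C5C=C(OC)C(=O)C(OC)=C5)[C@@H]4CO)cc3[C@H]2CO)ccc1OCc1ccccc1 | intermediate (not isolated)
17 | O-benzyl ether of the target, (1'R,2'S,5'R,6'S)-furofuran | COc1cc([C@H]2Oc3c(OC)cc([C@H]4OC[C@H]5[C@@H]4CO[C@@H]5c4cc(OC)c(O)c(OC)c4)cc3[C@H]2CO)ccc1OCc1ccccc1 | intermediate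
18 | CNP0126146.1: (1'R,2'S,5'R,6'S)-furofuran with C2' on C5 of the (2S,3S)-2-(4-hydroxy-3-methoxyphenyl)-3-(hydroxymethyl)-7-methoxy-2,3-dihydrobenzofuran and C6' on the 4-hydroxy-3,5-dimethoxyphenyl ring | COc1cc([C@H]2Oc3c(OC)cc([C@H]4OC[C@H]5[C@@H]4CO[C@@H]5c4cc(OC)c(O)c(OC)c4)cc3[C@H]2CO)ccc1O | target

**Count**

Total steps: 13. Longest linear sequence: 10 (steps 1–5 and 9–13).

**Steps most likely to fail**

1. Step 12. After ring opening the capture may be unselective (the benzylic cation taken by acetate or by an arene), or the new p-oxygenated benzylic ethers may re-ionise in the acidic medium and lose the exo,exo configuration. The fallback sets out from 14 and comes back at 17. LiOH in aqueous THF removes tether and acetate from 14 to give the trans-cyclobutane-1,2-dicarboxylic acid F1. The same PhI(OAc)2 oxidation then lets the two carboxylic acids capture the quinone methide and the cation as γ-lactones, the capture mode known from oxidative 8–8' coupling of hydroxycinnamic acids, to give the bis-lactone F2. LiAlH4 reduces it to the tetraol F3, and the classical acid-catalysed double cyclodehydration of such lignan tetraols (camphorsulfonic acid, CH2Cl2) closes the furofuran to 17.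

2. Step 10. Closure to the strained trans-fused eight-membered bis-lactone may be slow, so that E/Z isomerisation and oligomerisation take over, or the facial discrimination by the tether may be poor. The fallback sets out from 9 (with 7) and comes back at 15. Acid 9 is esterified (EDC·HCl, DMAP) with excess anti-pentane-2,4-diol (using the enantiomer that leads to 15) to the monoester F4, which is acryloylated to the acrylate F5 and joined to 7 by the same Heck reaction to give the dicinnamate F6. Irradiation at 405 nm with thioxanthone as triplet sensitiser then builds the cyclobutane stepwise through a 1,4-diradical, which can relax to the trans ring fusion of the nine-membered bis-lactone F7 before it closes, and LiAlH4 gives 15. The sense of induction would be assigned by a test reaction.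

3. Step 3. Oxidative addition at the hindered, electron-rich aryl iodide may be slow and the diazo group may be lost through palladium carbene pathways. The fallback sets out from 4 and comes back at 5. Pd(PPh3)4-catalysed coupling of 4 with the Reformatsky reagent BrZnCH2CO2Et (THF, rt), selective for C–I, gives the arylacetate F8, and Regitz diazo transfer (4-acetamidobenzenesulfonyl azide, DBU, MeCN) converts it to 5.

**Further compounds**

F1 | step 12 | (1R,2R,3S,4S)-3-(4-hydroxy-3,5-dimethoxyphenyl)-4-(dihydrobenzofuran-5-yl)cyclobutane-1,2-dicarboxylic acid | COc1cc([C@H]2Oc3c(OC)cc([C@@H]4[C@@H](C(=O)O)[C@H](C(=O)O)[C@H]4c4cc(OC)c(O)c(OC)c4)cc3[C@H]2CO)ccc1OCc1ccccc1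
F2 | step 12 | 2',6'-diaryl-3,7-dioxabicyclo[3.3.0]octane-4,8-dione (bis-lactone, same configuration as 17) | COc1cc([C@H]2Oc3c(OC)cc([C@H]4OC(=O)[C@H]5[C@@H]4C(=O)O[C@@H]5c4cc(OC)c(O)c(OC)c4)cc3[C@H]2CO)ccc1OCc1ccccc1
F3 | step 12 | 1,4-diaryl-2,3-bis(hydroxymethyl)butane-1,4-diol (tetraol) | COc1cc([C@H]2Oc3c(OC)cc([C@@H](O)[C@@H](CO)[C@H](CO)[C@H](O)c4cc(OC)c(O)c(OC)c4)cc3[C@H]2CO)ccc1OCc1ccccc1
F4 | step 10 | anti-4-hydroxypentan-2-yl (E)-3-(4-acetoxy-3,5-dimethoxyphenyl)prop-2-enoate (one enantiomer; pentanediol stereocentres left unspecified in the SMILES of F4–F7) | COc1cc(/C=C/C(=O)OC(C)CC(C)O)cc(OC)c1OC(C)=O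
F5 | step 10 | anti-4-(acryloyloxy)pentan-2-yl (E)-3-(4-acetoxy-3,5-dimethoxyphenyl)prop-2-enoate | COc1cc(/C=C/C(=O)OC(C)CC(C)OC(=O)C=C)cc(OC)c1OC(C)=O
F6 | step 10 | anti-pentane-2,4-diyl mixed (E,E)-dicinnamate | COc1cc([C@H]2Oc3c(OC)cc(/C=C/C(=O)OC(C)CC(C)OC(=O)/C=C/c4cc(OC)c(OC(C)=O)c(OC)c4)cc3[C@H]2CO)ccc1OCc1ccccc1
F7 | step 10 | all-trans cyclobutane bis-lactone on the anti-pentanediol tether (nine-membered ring) | COc1cc([C@H]2Oc3c(OC)cc([C@@H]4[C@H]5C(=O)OC(C)CC(C)OC(=O)[C@@H]5[C@H]4c4cc(OC)c(OC(C)=O)c(OC)c4)cc3[C@H]2CO)ccc1OCc1ccccc1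
F8 | step 3 | ethyl 2-(2-{[4-(benzyloxy)-3-methoxyphenyl]methoxy}-5-bromo-3-methoxyphenyl)acetate | CCOC(=O)Cc1cc(Br)cc(OC)c1OCc1ccc(OCc2ccccc2)c(OC)c1
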